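## Analysis of the target

The target 25 is a 3',8''-linked biflavanone. Rings A and C (O1, C2 to C8a) form a 5,7-dihydroxychroman-4-one, ring B (C1' to C6', OH at C4') is its C2 aryl group, and C3' of ring B is bonded to C8'' of a second chroman-4-one (rings D and E, 5''-OH, 7''-OMe) that carries a 4-hydroxyphenyl group (ring F) at C2''. The only stereocentres are C2 and C2'', both S, each a benzylic carbon bonded to a pyranone oxygen. They lie seven bonds apart across the biaryl bond, so neither can steer the other and each must be set by an external chiral agent. Both C2–O1 bonds are β to a ketone, so base or a strong Lewis acid can open either ring to a 2'-hydroxychalcone and racemise it; the five phenols therefore need protecting groups that come off under neutral conditions. The hard points are the C3'–C8'' bond, flanked by three oxygen-bearing ortho carbons (C4', C7'', C8a''), and ring D, a phloroglucinol whose three oxygens must end in three different states (ring ether O1'', free 5''-OH, methyl ether at C7''). The strategy rests on the fact that only the 7''-oxygen is para to the acyl-bearing C4a'', while O1'' and O5'' are ortho to it: a symmetrical 2,4,6-trimethoxyphenyl group can stand for ring D, and after acylation a chelating Lewis acid can tell the methyl ethers apart. Ring B (carbon at C1', aryl at C3', oxygen at C4') is the pattern that a 4-aryl-1-methoxy-3-silyloxybutadiene and a propiolate give on cycloaddition and aromatisation, so the hindered biaryl bond can be the benzylic bond of an arylacetic acid and need never be made by coupling.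

## Retrosynthetic reasoning

**25 from 24.** The five O–H bonds are traced back to benzyl ethers. Hydrogenolysis is neutral, spares the 7''-methyl ether and the ketones, and is the mildest last step for two base-labile flavanone centres.

**24 from 22.** The C2–H and C2''–H bonds (with C3–H and C3''–H) are removed, which leads back to the biflavone 22. Flavones are flat and robust and carry no stereocentre through the basic and acidic ring constructions. Both centres can then be set in one catalyst-controlled hydride transfer to the Re face of C2 and of C2'', just before deprotection.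

**22 from 20, and 20 from 18 and 19.** Ring C is cut at O1–C2 and C2–C3. Ring A arrives as the acetophenone 19 with C3 and C4 in place, and ring B supplies C2 at the carboxylic acid level, which is what the key step leaves at C1'. The forward sequence is O-acylation to 20, O-to-C acyl shift to the diketone 21 and cyclodehydration.

**18 from 17, and 17 from 14 and 15.** Ring E is cut at O1''–C2'' and C2''–C3''. The C2''=C3'' bond comes from an aldol condensation of the ring D acetyl group with aldehyde 15, and O1''–C2'' from oxidative closure of the chalcone 17. Closure must go onto the oxygen next to the biaryl bond, which is why the other ortho oxygen is benzylated in 14 and only the flanked phenol is left free.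

**14 from 13, 12 and 10.** The C4a''–C4'' bond is cut as a Friedel–Crafts acylation. In 10 the two free positions of the trimethoxyphenyl ring are equivalent, so the acylation has no regiochemical question. The two methyl ethers ortho to the new ketone are then cleaved under chelation control (13) and the phenols are sorted by benzylation (14).

**10 from 6 and 7.** Ring B is cut at C2'–C3' and C1'–C6', which gives the silyloxydiene 6 and the propiolate 7. Cutting here and not at C3'–C8'' avoids a triply ortho-substituted biaryl coupling. It also places the C4' oxygen (the former ketone oxygen) and the C1' ester in one step. The forward reaction must pair the aryl-bearing diene terminus with the β-carbon of 7 and then aromatise.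

**6 from 5, 4, 2, 1 and 3.** The diene is the enol silane of the β-methoxy enone 5. Enone 5 is the adduct of an alcohol to the ynone 4, which comes from the N-methoxy-N-methylamide 2 of the purchased acid 1 and the alkynyl Grignard reagent 3. These four steps are routine, so the risk of the route sits in the cycloaddition.

## Alternatives that were turned down

**Alternative 1:** Ring E would be cut at C3''–C4'' and O1''–C2''.
- Forward key step: a chiral phosphoric acid and an orthoformate would turn a 3-aryl salicylaldehyde (rings D and B already joined, chlorine at C1') into a 4-methoxy ortho-quinone methide cation. This cation would take up the styrene A2 in a [4+2] reaction and give the 2,4-cis (2S)-4-methoxyflavan A1.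
- For it: C2'' is set by the catalyst in the ring-forming step, so ring E needs no late reduction. On this point it is stronger than the chosen route, which leaves both centres to one demanding late reduction.
- Against it: A1 is at the flavan-4-ol ether oxidation level, so C4'' must later be raised to the ketone next to an electron-rich ring and a benzylic C2''–H. The cation is stabilised by two alkoxy groups and the ring oxygen, so a pathway outside the chiral ion pair can compete. The hindered C3'–C8'' bond must first be made by cross-coupling. Ring B leaves with only chlorine at C1', so ring C and C2 remain to be built through an aryl chloride while a base-labile C2'' centre is carried along.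
- Comparison: it needs two different stereochemical solutions and more functional-group changes. The chosen route offers instead a coupling-free biaryl bond, a C1' ester ready for ring C, and one operation for both stereocentres.

**Alternative 2:** Ring D would be built by cutting C8''–C8a'' and C6''–C7''.
- Forward key step: heating the cyclobutenone A4 with a ring B aryl methoxyalkyne opens A4 to a vinylketene, which adds to the alkyne by [2+2]. A 4π opening of the new cyclobutenone and 6π closure of the dienylketene would give the phenol A3.
- For it: like the chosen route it avoids biaryl cross-coupling. It is clearly stronger on one point: A3 emerges with the three ring D oxygens already told apart (free OH for O1'', methyl ether at C7'', benzyl ether at C5''), where the chosen route needs a double demethylation and a site-selective benzylation.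
- Against it: the aryl alkynyl ether is sensitive to acid and water and takes several steps from a ring B arene, and A4 is itself a strained, multistep building block. The acyl group for ring E must then be placed at C4a'' in competition with C6'', both flanked by two oxygens. Ring B arrives with bromine at C1', so the carbon for C2 is still missing.
- Comparison: the two precursors outweigh the four steps to the diene of the chosen route. The chosen route also has an acylation without a regiochemical question and a ring B that already carries the C1' ester.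

**Alternative 3:** Ring E would be cut at C4''–C4a''.
- Forward key step: an (S)-3-aryl-3-aryloxypropanoic acid, with the O1''–C2'' ether bond and the stereocentre already in place, would be activated by a perfluorinated carboxylic anhydride and would acylate C4a'' intramolecularly to give the (2S)-flavanone A5.
- For it: the closure is a six-membered Friedel–Crafts acylation at a position activated by three oxygens, and it is regiochemically forced because the other carbon ortho to the ether oxygen carries ring B. The stereocentre is made by a stoichiometric, well-understood displacement and not by reduction of a poorly electrophilic chromone; on this point it is the safer of the two.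
- Against it: C2'' is a benzylic ether carbon with a para-oxygenated aryl group and an electron-rich phenol as leaving group. Under strongly acidic acylating conditions, C2''–O1'' heterolysis or retro-oxa-Michael loss of the phenol threatens both the configuration and the ring. Making that ether by substitution at a secondary benzylic centre invites SN1 leakage. The phenol needed is of the type of A3, so ring D and the biaryl bond must be secured first, and ring C is again a separate task through an aryl bromide.
- Comparison: it is longer and carries an acid-labile stereocentre through an electrophilic step, whereas the chosen route keeps both pyranone rings achiral until the penultimate step.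

Key step: step 5

## Remarks on the chemistry (assumptions)

- The C3'–C8'' axis carries three ortho oxygen substituents; it is assumed not to be configurationally stable at room temperature, so it adds no stereoisomers.
- Compounds 1, 15 and 19 are taken as purchased.
- Step 13 is written with (S)-DTBM-SEGPHOS on the assumption that this ligand delivers hydride to the Re face of C2 and of C2''; if the sense is the opposite, the (R)-ligand is used.

## Route

Step 1
Reactants: 1 (2,4,6-trimethoxyphenyl)acetic acid
Product: 2 N-methoxy-N-methyl-2-(2,4,6-trimethoxyphenyl)acetamide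
Conditions: MeNH(OMe)·HCl, EDC·HCl, HOBt (cat.), Et3N, CH2Cl2, 0 °C to rt
Reagents that add atoms: N,O-dimethylhydroxylamine hydrochloride, CNOC.Cl
Why: Carbodiimide amide coupling; the N-methoxy-N-methylamide is chosen because its magnesium chelate stops the next addition at the ketone stage.

Step 2
Reactants: 2 N-methoxy-N-methyl-2-(2,4,6-trimethoxyphenyl)acetamide; 3 ethynylmagnesium bromide
Product: 4 1-(2,4,6-trimethoxyphenyl)but-3-yn-2-one
Conditions: THF, 0 °C; then cold 1 M HCl
Reagents that add atoms: none
Why: Weinreb ketone synthesis; the chelated tetrahedral adduct survives until the acidic quench, which also protonates the released amine so that it cannot add to the ynone.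

Step 3
Reactants: 4 1-(2,4,6-trimethoxyphenyl)but-3-yn-2-one
Product: 5 (3E)-4-methoxy-1-(2,4,6-trimethoxyphenyl)but-3-en-2-one
Conditions: MeOH, DABCO (10 mol%), 0 °C to rt
Reagents that add atoms: methanol, CO
Why: Amine-catalysed oxa-Michael addition of an alcohol to a terminal ynone; the reversible addition should settle on the (E)-β-methoxy enone, and the mild base leaves the benzylic ketone alone.

Step 4
Reactants: 5 (3E)-4-methoxy-1-(2,4,6-trimethoxyphenyl)but-3-en-2-one
Product: 6 trimethyl{[(1Z,3E)-4-methoxy-1-(2,4,6-trimethoxyphenyl)buta-1,3-dien-2-yl]oxy}silane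
Conditions: Me3SiOTf, Et3N, Et2O, 0 °C; pentane, filtration under argon; used crude
Reagents that add atoms: trimethylsilyl trifluoromethanesulfonate, C[Si](C)(C)OS(=O)(=O)C(F)(F)F
Why: Soft enolisation (O-silylation of the vinylogous ester, then deprotonation by the amine); only the benzylic CH2 can lose a proton, and the (Z)-enol silane, with the twisted aryl group trans to the vinyl group, is the less strained isomer.

Step 5
Reactants: 6 trimethyl{[(1Z,3E)-4-methoxy-1-(2,4,6-trimethoxyphenyl)buta-1,3-dien-2-yl]oxy}silane; 7 methyl prop-2-ynoate
Product: 10 methyl 4-hydroxy-3-(2,4,6-trimethoxyphenyl)benzoate, via cycloadduct 8 (not isolated), via aryl silyl ether 9 (not isolated)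
Conditions: 7 (3 equiv), toluene, 100 °C, sealed tube; then 1 M HCl, THF, rt
Reagents that add atoms: none
Why: This is a normal-demand Diels–Alder reaction of a 1-methoxy-3-silyloxybutadiene with an alkynoate; the closest known reaction type is the cycloaddition and aromatisation of such dienes with propiolates to 4-hydroxybenzoates. Ring B is closed by a concerted, suprafacial [4π+2π] cycloaddition in which C2'–C3' and C1'–C6' form in the same step, giving the cyclohexa-1,4-diene 8. The silyloxy and methoxy donors put the largest HOMO coefficient on the aryl-bearing terminus, which pairs with the β-carbon of 7, so the ester ends up para to the oxygen and meta to the aryl group. The (1Z,3E) geometry keeps both terminal substituents on the outside of the s-cis diene, and the dienophile is linear and small, which is what the twisted 2,6-dimethoxyaryl terminus needs. The two sp3 centres of 8 (3,6-cis) do not persist: acid ionises the doubly allylic methoxy group with help from the enol silane, loss of the C3' proton gives the aryl silyl ether 9, and aqueous acid frees the phenol. No lasting stereocentre is formed, and the trimethoxyarene takes no part.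

Step 6
Reactants: 10 methyl 4-hydroxy-3-(2,4,6-trimethoxyphenyl)benzoate
Product: 12 methyl 3-(3-acetyl-2,4,6-trimethoxyphenyl)-4-hydroxybenzoate, via O-acetyl ketone 11 (not isolated)
Conditions: Ac2O (3 equiv), Sc(OTf)3 (10 mol%), MeNO2, 50 °C; then K2CO3, MeOH, rt
Reagents that add atoms: acetic anhydride, CC(=O)OC(C)=O
Why: Friedel–Crafts acylation; the trimethoxy ring is far more nucleophilic than ring B (ester, acetylated phenol), its two free positions are equivalent, the ketone blocks a second acylation, and the phenol acetate formed alongside is removed by methanolysis.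

Step 7
Reactants: 12 methyl 3-(3-acetyl-2,4,6-trimethoxyphenyl)-4-hydroxybenzoate
Product: 13 methyl 3-(3-acetyl-2,4-dihydroxy-6-methoxyphenyl)-4-hydroxybenzoate
Conditions: BCl3 (5 equiv), CH2Cl2, −78 °C to rt; aqueous work-up
Reagents that add atoms: none
Why: Chelation-controlled ether cleavage; boron bound to the ketone oxygen reaches only the two ortho methoxy groups, chloride removes each methyl group by SN2, and the para (future 7'') methoxy group and the methyl ester should stay.

Step 8
Reactants: 13 methyl 3-(3-acetyl-2,4-dihydroxy-6-methoxyphenyl)-4-hydroxybenzoate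
Product: 14 methyl 3-[3-acetyl-4-(benzyloxy)-2-hydroxy-6-methoxyphenyl]-4-(benzyloxy)benzoate
Conditions: BnBr (2.1 equiv), K2CO3, DMF, rt
Reagents that add atoms: benzyl bromide, BrCc1ccccc1
Why: Williamson etherification under weak base; the ring B phenol and the less hindered chelated phenol react, while the 2-OH, hydrogen-bonded to the ketone and flanked by the biaryl bond, should be left for ring E.

Step 9
Reactants: 14 methyl 3-[3-acetyl-4-(benzyloxy)-2-hydroxy-6-methoxyphenyl]-4-(benzyloxy)benzoate; 15 4-(benzyloxy)benzaldehyde
Product: 17 4-(benzyloxy)-3-[4-(benzyloxy)-3-{(2E)-3-[4-(benzyloxy)phenyl]prop-2-enoyl}-2-hydroxy-6-methoxyphenyl]benzoic acid, via chalcone methyl ester 16 (not isolated)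
Conditions: KOH (excess), MeOH–THF–H2O, rt to 50 °C; then 1 M HCl
Reagents that add atoms: potassium hydroxide, [K+].[OH-]
Why: Claisen–Schmidt condensation of the methyl ketone with a non-enolisable aldehyde gives the (E)-chalcone; the excess hydroxide then saponifies the benzoate, which is wanted for step 11, and benzyl ethers are stable.

Step 10
Reactants: 17 4-(benzyloxy)-3-[4-(benzyloxy)-3-{(2E)-3-[4-(benzyloxy)phenyl]prop-2-enoyl}-2-hydroxy-6-methoxyphenyl]benzoic acid
Product: 18 4-(benzyloxy)-3-{5-(benzyloxy)-2-[4-(benzyloxy)phenyl]-7-methoxy-4-oxo-4H-chromen-8-yl}benzoic acid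
Conditions: I2 (10 mol%), DMSO, 130 °C
Reagents that add atoms: none
Why: Iodine/DMSO oxidative cyclisation of a 2'-hydroxychalcone (oxa-Michael closure, α-iodination, loss of HI, which DMSO re-oxidises); the only free phenol is the one next to the biaryl bond, which fixes the 8''-aryl regiochemistry of ring E.

Step 11
Reactants: 18 4-(benzyloxy)-3-{5-(benzyloxy)-2-[4-(benzyloxy)phenyl]-7-methoxy-4-oxo-4H-chromen-8-yl}benzoic acid; 19 1-[2,4-bis(benzyloxy)-6-hydroxyphenyl]ethan-1-one
Product: 20 2-acetyl-3,5-bis(benzyloxy)phenyl 4-(benzyloxy)-3-{5-(benzyloxy)-2-[4-(benzyloxy)phenyl]-7-methoxy-4-oxo-4H-chromen-8-yl}benzoate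
Conditions: DCC, DMAP (cat.), CH2Cl2, rt
Reagents that add atoms: none
Why: Steglich esterification; acyl transfer through the acylpyridinium ion overcomes the low nucleophilicity of the hydrogen-bonded phenol and puts the ring B acyl group next to the acetyl group.

Step 12
Reactants: 20 2-acetyl-3,5-bis(benzyloxy)phenyl 4-(benzyloxy)-3-{5-(benzyloxy)-2-[4-(benzyloxy)phenyl]-7-methoxy-4-oxo-4H-chromen-8-yl}benzoate
Product: 22 5,7-bis(benzyloxy)-2-[4-(benzyloxy)-3-{5-(benzyloxy)-2-[4-(benzyloxy)phenyl]-7-methoxy-4-oxo-4H-chromen-8-yl}phenyl]-4H-chromen-4-one, via 1,3-diketone 21 (not isolated)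
Conditions: LiN(SiMe3)2 (3.5 equiv), THF, −78 °C to rt; AcOH; then NaOAc, AcOH, 100 °C
Reagents that add atoms: none
Why: Baker–Venkataraman rearrangement (the ketone enolate attacks the neighbouring aryl ester through a six-membered transition state) followed by cyclodehydration of the o-hydroxyaryl 1,3-diketone to the chromone; buffered acetic acid spares the benzyl ethers.

Step 13
Reactants: 22 5,7-bis(benzyloxy)-2-[4-(benzyloxy)-3-{5-(benzyloxy)-2-[4-(benzyloxy)phenyl]-7-methoxy-4-oxo-4H-chromen-8-yl}phenyl]-4H-chromen-4-one
Product: 24 (2S)-5,7-bis(benzyloxy)-2-[4-(benzyloxy)-3-{(2S)-5-(benzyloxy)-2-[4-(benzyloxy)phenyl]-7-methoxy-4-oxo-3,4-dihydro-2H-chromen-8-yl}phenyl]-2,3-dihydro-4H-chromen-4-one, via bis(enol silane) 23 (not isolated)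
Conditions: Cu(OAc)2 (10 mol%), (S)-DTBM-SEGPHOS (11 mol%), (EtO)2MeSiH (5 equiv), toluene, 0 °C to rt; then 1 M HCl, THF, 0 °C
Reagents that add atoms: none
Why: Copper hydride-catalysed asymmetric conjugate reduction of chromones; the ligated monovalent copper hydride delivers hydride to the Re face of C2 and of C2'' independently (catalyst control, the sites being remote), each enolate is held as an enol silane, which blocks over-reduction and retro-oxa-Michael opening, and cold dilute acid frees the ketones.

Step 14
Reactants: 24 (2S)-5,7-bis(benzyloxy)-2-[4-(benzyloxy)-3-{(2S)-5-(benzyloxy)-2-[4-(benzyloxy)phenyl]-7-methoxy-4-oxo-3,4-dihydro-2H-chromen-8-yl}phenyl]-2,3-dihydro-4H-chromen-4-one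
Product: 25 (2S)-5,7-dihydroxy-2-[4-hydroxy-3-{(2S)-5-hydroxy-2-(4-hydroxyphenyl)-7-methoxy-4-oxo-3,4-dihydro-2H-chromen-8-yl}phenyl]-2,3-dihydro-4H-chromen-4-one
Conditions: H2 (1 atm), 10% Pd/C, EtOAc–MeOH, rt
Reagents that add atoms: none
Why: Hydrogenolysis of five benzyl aryl ethers under neutral conditions; the methyl ether, the aryl ketones and the C2 and C2'' centres should be untouched if the reaction is stopped once debenzylation is complete.

## Compound list

1 | (2,4,6-trimethoxyphenyl)acetic acid | COc1cc(OC)c(CC(=O)O)c(OC)c1 | starting material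
2 | N-methoxy-N-methyl-2-(2,4,6-trimethoxyphenyl)acetamide | COc1cc(OC)c(CC(=O)N(C)OC)c(OC)c1 | intermediate
3 | ethynylmagnesium bromide | C#C[Mg]Br | starting material
4 | 1-(2,4,6-trimethoxyphenyl)but-3-yn-2-one | COc1cc(OC)c(CC(=O)C#C)c(OC)c1 | intermediate
5 | (3E)-4-methoxy-1-(2,4,6-trimethoxyphenyl)but-3-en-2-one | CO/C=C/C(=O)Cc1c(OC)cc(OC)cc1OC | intermediate
6 | trimethyl{[(1Z,3E)-4-methoxy-1-(2,4,6-trimethoxyphenyl)buta-1,3-dien-2-yl]oxy}silane | CO/C=C/C(O[Si](C)(C)C)=C/c1c(OC)cc(OC)cc1OC | intermediate
7 | methyl prop-2-ynoate | C#CC(=O)OC | starting material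
8 | methyl 3,6-cis-6-methoxy-3-(2,4,6-trimethoxyphenyl)-4-[(trimethylsilyl)oxy]cyclohexa-1,4-diene-1-carboxylate (racemic, one enantiomer drawn) | COC(=O)C1=C[C@H](c2c(OC)cc(OC)cc2OC)C(O[Si](C)(C)C)=C[C@@H]1OC | intermediate (not isolated)
9 | methyl 3-(2,4,6-trimethoxyphenyl)-4-[(trimethylsilyl)oxy]benzoate | COC(=O)c1ccc(O[Si](C)(C)C)c(-c2c(OC)cc(OC)cc2OC)c1 | intermediate (not isolated)
10 | methyl 4-hydroxy-3-(2,4,6-trimethoxyphenyl)benzoate | COC(=O)c1ccc(O)c(-c2c(OC)cc(OC)cc2OC)c1 | intermediate
11 | methyl 4-(acetyloxy)-3-(3-acetyl-2,4,6-trimethoxyphenyl)benzoate | COC(=O)c1ccc(OC(C)=O)c(-c2c(OC)cc(OC)c(C(C)=O)c2OC)c1 | intermediate (not isolated)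
12 | methyl 3-(3-acetyl-2,4,6-trimethoxyphenyl)-4-hydroxybenzoate | COC(=O)c1ccc(O)c(-c2c(OC)cc(OC)c(C(C)=O)c2OC)c1 | intermediate
13 | methyl 3-(3-acetyl-2,4-dihydroxy-6-methoxyphenyl)-4-hydroxybenzoate | COC(=O)c1ccc(O)c(-c2c(OC)cc(O)c(C(C)=O)c2O)c1 | intermediate
14 | methyl 3-[3-acetyl-4-(benzyloxy)-2-hydroxy-6-methoxyphenyl]-4-(benzyloxy)benzoate | COC(=O)c1ccc(OCc2ccccc2)c(-c2c(OC)cc(OCc3ccccc3)c(C(C)=O)c2O)c1 | intermediate
15 | 4-(benzyloxy)benzaldehyde | O=Cc1ccc(OCc2ccccc2)cc1 | starting material
16 | methyl 4-(benzyloxy)-3-[4-(benzyloxy)-3-{(2E)-3-[4-(benzyloxy)phenyl]prop-2-enoyl}-2-hydroxy-6-methoxyphenyl]benzoate | COC(=O)c1ccc(OCc2ccccc2)c(-c2c(OC)cc(OCc3ccccc3)c(C(=O)/C=C/c3ccc(OCc4ccccc4)cc3)c2O)c1 | intermediate (not isolated)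
17 | 4-(benzyloxy)-3-[4-(benzyloxy)-3-{(2E)-3-[4-(benzyloxy)phenyl]prop-2-enoyl}-2-hydroxy-6-methoxyphenyl]benzoic acid | OC(=O)c1ccc(OCc2ccccc2)c(-c2c(OC)cc(OCc3ccccc3)c(C(=O)/C=C/c3ccc(OCc4ccccc4)cc3)c2O)c1 | intermediate
18 | 4-(benzyloxy)-3-{5-(benzyloxy)-2-[4-(benzyloxy)phenyl]-7-methoxy-4-oxo-4H-chromen-8-yl}benzoic acid | OC(=O)c1ccc(OCc2ccccc2)c(-c2c(OC)cc(OCc3ccccc3)c3c2OC(c2ccc(OCc4ccccc4)cc2)=CC3=O)c1 | intermediate
19 | 1-[2,4-bis(benzyloxy)-6-hydroxyphenyl]ethan-1-one | CC(=O)c1c(O)cc(OCc2ccccc2)cc1OCc1ccccc1 | starting material
20 | 2-acetyl-3,5-bis(benzyloxy)phenyl 4-(benzyloxy)-3-{5-(benzyloxy)-2-[4-(benzyloxy)phenyl]-7-methoxy-4-oxo-4H-chromen-8-yl}benzoate | CC(=O)c1c(OCc2ccccc2)cc(OCc2ccccc2)cc1OC(=O)c1ccc(OCc2ccccc2)c(-c2c(OC)cc(OCc3ccccc3)c3c2OC(c2ccc(OCc4ccccc4)cc2)=CC3=O)c1 | intermediate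
21 | 1-[2,4-bis(benzyloxy)-6-hydroxyphenyl]-3-[4-(benzyloxy)-3-{5-(benzyloxy)-2-[4-(benzyloxy)phenyl]-7-methoxy-4-oxo-4H-chromen-8-yl}phenyl]propane-1,3-dione | O=C(CC(=O)c1ccc(OCc2ccccc2)c(-c2c(OC)cc(OCc3ccccc3)c3c2OC(c2ccc(OCc4ccccc4)cc2)=CC3=O)c1)c1c(O)cc(OCc2ccccc2)cc1OCc1ccccc1 | intermediate (not isolated)
22 | 5,7-bis(benzyloxy)-2-[4-(benzyloxy)-3-{5-(benzyloxy)-2-[4-(benzyloxy)phenyl]-7-methoxy-4-oxo-4H-chromen-8-yl}phenyl]-4H-chromen-4-one | COc1cc(OCc2ccccc2)c2c(c1-c1cc(C3=CC(=O)c4c(OCc5ccccc5)cc(OCc5ccccc5)cc4O3)ccc1OCc1ccccc1)OC(c1ccc(OCc3ccccc3)cc1)=CC2=O | intermediate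
23 | bis(enol silane) of 24: the (2S,2''S)-bis(2H-chromene) in which O4 and O4'' each carry a SiMe(OEt)2 group | COc1cc(OCc2ccccc2)c2c(c1-c1cc([C@@H]3C=C(O[Si](C)(OCC)OCC)c4c(OCc5ccccc5)cc(OCc5ccccc5)cc4O3)ccc1OCc1ccccc1)O[C@H](c1ccc(OCc3ccccc3)cc1)C=C2O[Si](C)(OCC)OCC | intermediate (not isolated)
24 | (2S)-5,7-bis(benzyloxy)-2-[4-(benzyloxy)-3-{(2S)-5-(benzyloxy)-2-[4-(benzyloxy)phenyl]-7-methoxy-4-oxo-3,4-dihydro-2H-chromen-8-yl}phenyl]-2,3-dihydro-4H-chromen-4-one | COc1cc(OCc2ccccc2)c2c(c1-c1cc([C@@H]3CC(=O)c4c(OCc5ccccc5)cc(OCc5ccccc5)cc4O3)ccc1OCc1ccccc1)O[C@H](c1ccc(OCc3ccccc3)cc1)CC2=O | intermediate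
25 | (2S)-5,7-dihydroxy-2-[4-hydroxy-3-{(2S)-5-hydroxy-2-(4-hydroxyphenyl)-7-methoxy-4-oxo-3,4-dihydro-2H-chromen-8-yl}phenyl]-2,3-dihydro-4H-chromen-4-one | COc1cc(O)c2c(c1-c1cc([C@@H]3CC(=O)c4c(O)cc(O)cc4O3)ccc1O)O[C@H](c1ccc(O)cc1)CC2=O | target

## Step count and least certain steps

Total: 14 steps. Longest linear sequence: 14 steps, from 1 to 25; 3, 7, 15 and 19 enter as purchased reagents.

**Step 5 (key step).** The cycloaddition may be slow or fail because the aryl-bearing diene terminus is shielded by two ortho methoxy groups. Hydrolysis of the enol silane, thermal oligomerisation of the propiolate or a stepwise Michael-type addition to open-chain products could then take over.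
Fallback: the benzannulation is given up and the biaryl bond is made by Suzuki–Miyaura coupling. This fallback does not branch from a route intermediate. It sets out from purchased methyl 3-bromo-4-hydroxybenzoate F1 and (2,4,6-trimethoxyphenyl)boronic acid F2 in place of 1 (compounds 1 to 9 are bypassed) and comes back to the route at 10. The conditions would be Pd(OAc)2, SPhos, K3PO4, toluene–water, 90 °C; the dialkylbiarylphosphine is chosen for the doubly ortho-substituted, protodeboronation-prone boronic acid.

**Step 13.** Conversion may be poor because both chromones are vinylogous esters deactivated by peri and para alkoxy groups. Facial selectivity may differ between the two rings (C2'' lies next to the 8''-aryl group). The copper enolate may also open by β-elimination of phenoxide, followed by over-reduction.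
Fallback: from 22, homogeneous asymmetric hydrogenation of the C=C and C=O bonds of both pyranones (H2, Ru(cod)(2-methylallyl)2 with a chiral N-heterocyclic carbene ligand, KOt-Bu) should give the bis(flavan-4-ol) F3. Re-oxidation of the two benzylic alcohols with Dess–Martin periodinane then returns to the route at 24, with C2 and C2'' untouched by the oxidation.

**Step 7.** The second ether cleavage may stall once the first phenoxide locks the ketone in a boron chelate; on forcing, the ester or the 7''-methyl group may be lost.
Fallback: from 10, acylation and cleavage are merged in one aluminium-mediated operation (acetyl chloride, excess AlCl3, CH2Cl2 then 1,2-dichloroethane at 60 °C), in which each ortho methyl group is lost on formation of an aluminium phenoxide–ketone chelate. This bypasses 12, comes back at 13 and makes no new compound.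

**Step 8.** Site selectivity between the two chelated ring D phenols may be poor, which would put the benzyl group on the oxygen needed for ring E and lead to the 6''-aryl isomer.
Fallback: from 13, the two phenols ortho to the biaryl bond (O4' and the ring D 2-OH) form a 2,2'-biphenol. They are tied as a seven-membered acetonide F4 (2,2-dimethoxypropane, camphorsulfonic acid). The only free phenol is then benzylated to F5 (BnBr, K2CO3, DMF, 60 °C). Dilute HCl in THF removes the acetonide to give the diol F6, and one equivalent of BnBr with K2CO3 in acetone benzylates the unchelated ring B phenol, returning to the route at 14.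

## Further compounds

F1 | step 5 | methyl 3-bromo-4-hydroxybenzoate | COC(=O)c1ccc(O)c(Br)c1
F2 | step 5 | (2,4,6-trimethoxyphenyl)boronic acid | COc1cc(OC)c(B(O)O)c(OC)c1
F3 | step 13 | (2S)-5,7-bis(benzyloxy)-2-[4-(benzyloxy)-3-{(2S)-5-(benzyloxy)-2-[4-(benzyloxy)phenyl]-4-hydroxy-7-methoxy-3,4-dihydro-2H-chromen-8-yl}phenyl]-3,4-dihydro-2H-chromen-4-ol (configuration at C4 and C4'' not specified) | COc1cc(OCc2ccccc2)c2c(c1-c1cc([C@@H]3CC(O)c4c(OCc5ccccc5)cc(OCc5ccccc5)cc4O3)ccc1OCc1ccccc1)O[C@H](c1ccc(OCc3ccccc3)cc1)CC2O
F0 | step 7 | none | none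
F4 | step 8 | methyl 4-acetyl-3-hydroxy-1-methoxy-6,6-dimethyldibenzo[d,f][1,3]dioxepine-10-carboxylate (acetonide of 13 bridging O4' and the ring D 2-oxygen) | COC(=O)c1ccc2c(c1)-c1c(OC)cc(O)c(C(C)=O)c1OC(C)(C)O2
F5 | step 8 | methyl 4-acetyl-3-(benzyloxy)-1-methoxy-6,6-dimethyldibenzo[d,f][1,3]dioxepine-10-carboxylate | COC(=O)c1ccc2c(c1)-c1c(OC)cc(OCc3ccccc3)c(C(C)=O)c1OC(C)(C)O2
F6 | step 8 | methyl 3-[3-acetyl-4-(benzyloxy)-2-hydroxy-6-methoxyphenyl]-4-hydroxybenzoate | COC(=O)c1ccc(O)c(-c2c(OC)cc(OCc3ccccc3)c(C(C)=O)c2O)c1
A1 | alternative 1 | (2S,4S)-5-(benzyloxy)-8-[2-(benzyloxy)-5-chlorophenyl]-2-[4-(benzyloxy)phenyl]-4,7-dimethoxy-3,4-dihydro-2H-chromene (2,4-cis) | COc1cc(OCc2ccccc2)c2c(c1-c1cc(Cl)ccc1OCc1ccccc1)O[C@H](c1ccc(OCc3ccccc3)cc1)C[C@@H]2OC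
A2 | alternative 1 | 1-(benzyloxy)-4-ethenylbenzene | C=Cc1ccc(OCc2ccccc2)cc1
A3 | alternative 2 | 5-(benzyloxy)-2-[2-(benzyloxy)-5-bromophenyl]-3-methoxyphenol | COc1cc(OCc2ccccc2)cc(O)c1-c1cc(Br)ccc1OCc1ccccc1
A4 | alternative 2 | 3-(benzyloxy)cyclobut-2-en-1-one | O=C1CC(OCc2ccccc2)=C1
A5 | alternative 3 | 4-[(2S)-5-(benzyloxy)-8-[2-(benzyloxy)-5-bromophenyl]-7-methoxy-4-oxo-3,4-dihydro-2H-chromen-2-yl]phenyl acetate | COc1cc(OCc2ccccc2)c2c(c1-c1cc(Br)ccc1OCc1ccccc1)O[C@H](c1ccc(OC(C)=O)cc1)CC2=O
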